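The readings are simulated with made-up constants; noise was put on by code.

I decided to follow one molecule through this flask before integrating anything. Starting material opens, and at the fork open intermediate either closes again or meets second intermediate and becomes target. Starting material and open intermediate therefore form one pool, with target as its exit. The bench rule says that with gas held and second intermediate steady at the same level in each run, this exit is pseudo-first-order, so percent yield at a given time should not depend on the charge.

| setting | south-west | north-east | flask |
|---|---|---|---|
| starting material | 0.12 M (in portions, 2) | 0.50 M (in portions, 2) | 0.25 M (in portions, 2) |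
| gas | 140 mM (held) | 140 mM (held) | 140 mM (held) |
| remark | run made earlier; portions every 2.0 min | run made earlier; portions every 2.0 min | the portions of starting material follow each other after 2.0 min, the first at the start |
| time |  |  | 40 min |

| run | time / min | target / % | open intermediate / % |
|---|---|---|---|
| south-west | 2.00 | 1.5 | 5.8 |
| south-west | 6.00 | 6.8 | 17.1 |
| south-west | 12.0 | 21.8 | 18.2 |
| south-west | 15.0 | 29.8 | 15.2 |
| south-west | 25.0 | 47.3 | 12.8 |
| south-west | 30.0 | 54.9 | 9.7 |
| south-west | 40.0 | 67.5 | 5.7 |
| north-east | 6.00 | 6.9 | 18.8 |
| north-east | 12.0 | 18.2 | 20.1 |
| north-east | 15.0 | 23.4 | 19.4 |
| north-east | 25.0 | 38.0 | 17.2 |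
| north-east | 30.0 | 46.5 | 13.1 |
| north-east | 40.0 | 57.9 | 10.1 |

(scatter of a reading: 1 percentage point)

- concentration of target at 40 min, in M
- concentration of open intermediate at 40 min, in M
- concentration of starting material at 40 min, in M

- at the start none of partner is dissolved
- what may be going on: starting material <-> open intermediate; partner -> second intermediate; open intermediate + second intermediate -> target; 2 second intermediate -> homo product; gas <-> partner

The rule met its border inside these runs. At 40.0 min, the target readings of the two runs differed by 9.6 percentage points, more than the scatter of 1 point. I took the pool as the charge less target and read its loss per minute from 15.0 min to 40.0 min: 0.0308 min⁻¹ in the south-west run and 0.0239 min⁻¹ in the north-east run, which is slower. The ratio of these two readings, north-east over south-west, was 0.776 for 4.17 times the charge. On a log scale of charge, this flask lies 0.514 of the way across, so I took its escape constant κ, the fraction of the pool becoming target per minute, as 0.0273 min⁻¹. Starting from an interpolated pool of 73.5% at 15.0 min, that gave me an estimate of 0.157 M of target at 40 min in this flask.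

The forecast gave 0.156 M of target (0.144 M to 0.168 M), 0.02 M of open intermediate (0.014 M to 0.027 M) and 0.074 M of starting material (0.058 M to 0.088 M); its ground for the target was the yield at 40 min, “Interpolating on log concentration”.

The flask gave 0.162 M of target, 0.0209 M of open intermediate and 0.0668 M of starting material, each inside the forecast's range. In this flask second intermediate stood at 0.0205 M at 20.0 min and 0.0227 M at 40.0 min. Applying κ to this flask's pool left beside 35.8% of target at 20.0 min gives an estimate of 0.157 M of target at 40 min.

    starting material ⇌ open intermediate (K = 0.530, k = 0.0748 min⁻¹)
    partner → second intermediate (k = 0.0986 min⁻¹)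
    open intermediate + second intermediate → target (k = 5.76 M⁻¹ min⁻¹)
    2 second intermediate → homo product (k = 10.6 M⁻¹ min⁻¹)
    gas ⇌ partner, rate k5*(csat - [partner]) (kL = 12.7 min⁻¹)

For the neighbour charged with 0.42 M, the same interpolation gives κ = 0.0248 min⁻¹ and 0.249 M of target. The computed neighbour held 0.256 M of target at 40 min, which is 60.9% of its charge.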